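The numbers in the tables stem from a simulated flask for an exercise; the scatter is artificial.

in all of them: starting material 0.25 M

|  | reagent | remark | time |
|---|---|---|---|
| amber | 1.2 equiv | the very flask that is asked about, followed so far |  |
| flask | 1.20 equiv |  | 15 h |

amber run (percent of the starting material charged)

| time / h | starting material / % | product / % |
|---|---|---|
| 1.00 | 32.5 | 67.0 |
| 2.00 | 27.9 | 74.1 |
| 3.00 | 25.1 | 74.3 |
| 4.00 | 24.3 | 75.2 |
| 5.00 | 26.2 | 77.0 |
| 6.00 | 21.0 | 78.0 |
| 8.00 | 23.3 | 80.2 |

(scatter of a reading: 1 percentage point)

- the earlier runs do not show how much of reagent is bound; that part of a forecast is a guess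

1. part of the starting material that has reacted at 15 h
2. share of the unused reagent that is free and not bound as idle adduct, at 15 h

1. By plain count a stall in this flask is impossible: 1.20 equiv of reagent is charged, and at 8.00 h the amber run, which is this same flask so far, has converted about 78.5 %, taking the mean of starting material lost and product gained, so part of the charge has not reacted. Yet its conversion crawls.

2. So I count doublings of elapsed time, not hours. At 1.00 h the same mean gives 67.3 %, and 3.00 doublings later it gives the value above. That makes 3.7 percentage points for each doubling, my gain per doubling.

3. From 8.00 h to 15 h is 0.907 doublings, so I commit to 81.8 % reacted. This count says nothing about bound reagent.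

4. The forecast gives 83 % reacted, on the ground that “The rate is still falling”, and calls its 4 % free a guess. Its conversion stands 1.2 points above my count.

5. The flask gives 82.2 % reacted and 1.94 % free.

    starting material ⇌ intermediate + leaving ligand, settled at all times (K = 3.10 × 10⁻⁴ M)
    reagent + intermediate → product (k = 4100 M⁻¹ h⁻¹)
    reagent + leaving ligand ⇌ idle adduct, settled at all times (K = 450 M⁻¹)

In this flask, free reagent has a half-life of 0.74 min in the step to product at 0.00600 h, and 1.4 h at 15.0 h, which is still short against the time. At that hour the idle adduct, the reagent's resting state, stands at 0.0929 M, more than the 0.00184 M of free reagent. Carried 3.32 doublings on from 82.2 %, the gain per doubling gives 94.5 % for this flask at 150 h, and the flask stands at 94.7 %.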